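**Retrosynthetic overview**
- Last operation: neutral hydrogenolysis of four benzyl groups, so the 3,4-dihydroxybutanoate ester is never exposed to acid or base and cannot lactonise.
- Aryl ester C(=O)–O bond: 300 nm cycloreversion of a 2,2-dimethylbenzodioxinone to a quinone ketene, trapped by benzyl (S)-3-hydroxybutanoate.
- Side-chain ester: acylation of the (R)-2-hydroxypropyl arene with an (R,R)-diester acid built from dimethyl (R)-malate and tert-butyl (R)-3-hydroxybutanoate.
- Aryl–CH2 bond: visible-light nickel/photoredox reductive coupling of the benzodioxinone 5-triflate with (R)-propylene oxide (new on this substrate class).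
- No ring is built: the benzene and dioxinone rings are bought together; the epoxide is opened in step 3 and the dioxinone in step 10.

Assumption: the five building blocks marked as starting materials in the compound list, including both 3-hydroxybutanoate esters, are taken as catalogue items.

**Step 1**
Reactants: 1 5,7-dihydroxy-2,2-dimethyl-4H-1,3-benzodioxin-4-one
Product: 2 7-(benzyloxy)-5-hydroxy-2,2-dimethyl-4H-1,3-benzodioxin-4-one
Conditions: BnBr (1.05 equiv), K2CO3 (1.1 equiv), acetone, rt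
Reagents that add atoms: benzyl bromide, BrCc1ccccc1
Why: Williamson ether synthesis; the 5-OH is tied up in a hydrogen bond to the peri carbonyl, so only the free, more acidic 7-OH is alkylated.

**Step 2**
Reactants: 2 7-(benzyloxy)-5-hydroxy-2,2-dimethyl-4H-1,3-benzodioxin-4-one
Product: 3 7-(benzyloxy)-2,2-dimethyl-4-oxo-4H-1,3-benzodioxin-5-yl trifluoromethanesulfonate
Conditions: Tf2O (1.2 equiv), pyridine, CH2Cl2, 0 °C
Reagents that add atoms: trifluoromethanesulfonic anhydride, O=S(=O)(OS(=O)(=O)C(F)(F)F)C(F)(F)F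
Why: O-sulfonylation of the one remaining phenol, which turns the C5–O bond into a cross-coupling handle.

**Step 3**
Reactants: 3 7-(benzyloxy)-2,2-dimethyl-4-oxo-4H-1,3-benzodioxin-5-yl trifluoromethanesulfonate; 4 (R)-propylene oxide
Product: 6 7-(benzyloxy)-5-[(2R)-2-hydroxypropyl]-2,2-dimethyl-4H-1,3-benzodioxin-4-one, via (2R)-1-iodopropan-2-ol 5 (not isolated)
Conditions: NiBr2·DME (10 mol %), 4,4'-di-tert-butyl-2,2'-bipyridine (12 mol %), 4CzIPN (2,4,5,6-tetra(carbazol-9-yl)isophthalonitrile, 3 mol %), Et3N·HI (1.0 equiv), Et3N (3 equiv), 4 (3 equiv), degassed DMA, 450 nm LEDs, 25 °C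
Reagents that add atoms: none
Why: Proposed new method: a nickel/organic-photoredox reductive cross-electrophile coupling that joins an aryl triflate (in place of an aryl iodide or bromide) to a terminal epoxide through an iodide relay; Et3N·HI opens 4 by SN2 attack at the unsubstituted carbon to give iodohydrin 5 without touching the C–O stereocenter, zerovalent nickel (formed from divalent nickel by the reduced photocatalyst, with Et3N as terminal reductant) adds to the electron-poor, carbonyl-flanked C–OTf bond of 3, iodide replaces triflate on the arylnickel species, the primary radical formed from 5 by halogen abstraction is captured, and the resulting trivalent aryl(alkyl)nickel reductively eliminates the aryl–CH2 bond and returns iodide; the benzodioxinone does not absorb at 450 nm and is kept for step 10; the closest known reactions are the nickel/photoredox coupling of aryl iodides with aliphatic epoxides via iodohydrins and the nickel-catalysed reductive coupling of aryl triflates with alkyl halides.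

**Step 4**
Reactants: 7 dimethyl (R)-malate
Product: 8 methyl (3R)-3,4-dihydroxybutanoate
Conditions: BH3·SMe2 (1.05 equiv), NaBH4 (5 mol %), THF, rt; MeOH quench
Reagents that add atoms: none
Why: hydroxyl-directed chemoselective borane reduction; the alkoxyborane formed at the free OH delivers hydride only to the neighbouring ester, and the stereocenter bought in 7 is not touched.

**Step 5**
Reactants: 8 methyl (3R)-3,4-dihydroxybutanoate
Product: 9 methyl (3R)-3,4-bis(benzyloxy)butanoate
Conditions: BnOC(=NH)CCl3 (2.6 equiv), TfOH (5 mol %), CH2Cl2/cyclohexane, 0 °C to rt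
Reagents that add atoms: benzyl 2,2,2-trichloroacetimidate, N=C(OCc1ccccc1)C(Cl)(Cl)Cl
Why: acid-catalysed trichloroacetimidate benzylation needs no base, so the β-hydroxy ester cannot eliminate, and the primary OH is capped first, which shuts off lactonisation.

**Step 6**
Reactants: 9 methyl (3R)-3,4-bis(benzyloxy)butanoate
Product: 10 (3R)-3,4-bis(benzyloxy)butanoic acid
Conditions: LiOH·H2O (1.5 equiv), THF/H2O, 0 °C; then 1 M HCl to pH 3
Reagents that add atoms: lithium hydroxide, [Li+].[OH-]
Why: saponification of an unhindered methyl ester, run cold so that E1cB loss of benzyl alkoxide stays negligible.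

**Step 7**
Reactants: 10 (3R)-3,4-bis(benzyloxy)butanoic acid; 11 tert-butyl (3R)-3-hydroxybutanoate
Product: 13 tert-butyl (3R)-3-{[(3R)-3,4-bis(benzyloxy)butanoyl]oxy}butanoate, via (3R)-3,4-bis(benzyloxy)butanoyl chloride 12 (not isolated)
Conditions: (COCl)2, DMF (cat.), CH2Cl2, 0 °C to rt, evaporate; then 11, pyridine, CH2Cl2, 0 °C to rt
Reagents that add atoms: none
Why: esterification through the acyl chloride (nucleophilic acyl substitution); no bond to either stereocenter is broken, so both are retained.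

**Step 8**
Reactants: 13 tert-butyl (3R)-3-{[(3R)-3,4-bis(benzyloxy)butanoyl]oxy}butanoate
Product: 14 (3R)-3-{[(3R)-3,4-bis(benzyloxy)butanoyl]oxy}butanoic acid
Conditions: TFA/CH2Cl2 (1:4), 0 °C to rt
Reagents that add atoms: none
Why: acidolysis of the tert-butyl ester via the tert-butyl cation; benzyl ethers and the secondary alkyl ester are stable, and no free hydroxyl is present to lactonise.

**Step 9**
Reactants: 6 7-(benzyloxy)-5-[(2R)-2-hydroxypropyl]-2,2-dimethyl-4H-1,3-benzodioxin-4-one; 14 (3R)-3-{[(3R)-3,4-bis(benzyloxy)butanoyl]oxy}butanoic acid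
Product: 16 (2R)-1-[7-(benzyloxy)-2,2-dimethyl-4-oxo-4H-1,3-benzodioxin-5-yl]propan-2-yl (3R)-3-{[(3R)-3,4-bis(benzyloxy)butanoyl]oxy}butanoate, via (3R)-3-{[(3R)-3,4-bis(benzyloxy)butanoyl]oxy}butanoyl chloride 15 (not isolated)
Conditions: 14 (1.3 equiv), (COCl)2, DMF (cat.), CH2Cl2, 0 °C to rt, evaporate; then 6, pyridine, CH2Cl2, -20 °C to rt
Reagents that add atoms: none
Why: acyl chloride esterification with pyridine at low temperature, chosen over carbodiimide/DMAP to keep E1cB loss of the β-acyloxy group and attack of the alcohol on its own dioxinone slow; the carbinol centre of 6 is retained.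

**Step 10**
Reactants: 16 (2R)-1-[7-(benzyloxy)-2,2-dimethyl-4-oxo-4H-1,3-benzodioxin-5-yl]propan-2-yl (3R)-3-{[(3R)-3,4-bis(benzyloxy)butanoyl]oxy}butanoate; 17 benzyl (3S)-3-hydroxybutanoate
Product: 19 benzyl (3S)-3-({4-(benzyloxy)-2-hydroxy-6-[(2R)-2-({(3R)-3-{[(3R)-3,4-bis(benzyloxy)butanoyl]oxy}butanoyl}oxy)propyl]benzoyl}oxy)butanoate, via quinone ketene 18 (not isolated)
Conditions: 17 (3 equiv), hν (300 nm), degassed CH2Cl2 (0.01 M), rt
Reagents that add atoms: none
Why: photochemical retro-[4+2] of the benzodioxinone expels acetone and gives an o-quinone ketene whose unhindered sp carbon is captured by the secondary alcohol (photochemical acyl transfer by ketene trapping); the 2-OH is regenerated and the carbinol carbon of 17 keeps its (S) configuration.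

**Step 11**
Reactants: 19 benzyl (3S)-3-({4-(benzyloxy)-2-hydroxy-6-[(2R)-2-({(3R)-3-{[(3R)-3,4-bis(benzyloxy)butanoyl]oxy}butanoyl}oxy)propyl]benzoyl}oxy)butanoate
Product: 20 target
Conditions: H2 (1 atm), 10% Pd/C, EtOAc, rt
Reagents that add atoms: none
Why: catalytic hydrogenolysis removes the benzyl ester, the aryl benzyl ether and both alkyl benzyl ethers under neutral conditions; no stereocenter is benzylic, and the four ester links and the homobenzylic C–O bond are inert.

**Compound list**
1 | 5,7-dihydroxy-2,2-dimethyl-4H-1,3-benzodioxin-4-one | CC1(C)Oc2cc(O)cc(O)c2C(=O)O1 | starting material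
2 | 7-(benzyloxy)-5-hydroxy-2,2-dimethyl-4H-1,3-benzodioxin-4-one | CC1(C)Oc2cc(OCc3ccccc3)cc(O)c2C(=O)O1 | intermediate
3 | 7-(benzyloxy)-2,2-dimethyl-4-oxo-4H-1,3-benzodioxin-5-yl trifluoromethanesulfonate | CC1(C)Oc2cc(OCc3ccccc3)cc(OS(=O)(=O)C(F)(F)F)c2C(=O)O1 | intermediate
4 | (R)-propylene oxide, (2R)-2-methyloxirane | C[C@@H]1CO1 | starting material
5 | (2R)-1-iodopropan-2-ol | C[C@@H](O)CI | intermediate
6 | 7-(benzyloxy)-5-[(2R)-2-hydroxypropyl]-2,2-dimethyl-4H-1,3-benzodioxin-4-one | CC1(C)Oc2cc(OCc3ccccc3)cc(C[C@@H](C)O)c2C(=O)O1 | intermediate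
7 | dimethyl (R)-malate, dimethyl (2R)-2-hydroxybutanedioate | COC(=O)C[C@@H](O)C(=O)OC | starting material
8 | methyl (3R)-3,4-dihydroxybutanoate | COC(=O)C[C@@H](O)CO | intermediate
9 | methyl (3R)-3,4-bis(benzyloxy)butanoate | COC(=O)C[C@@H](OCc1ccccc1)COCc1ccccc1 | intermediate
10 | (3R)-3,4-bis(benzyloxy)butanoic acid | OC(=O)C[C@@H](OCc1ccccc1)COCc1ccccc1 | intermediate
11 | tert-butyl (3R)-3-hydroxybutanoate | C[C@@H](O)CC(=O)OC(C)(C)C | starting material
12 | (3R)-3,4-bis(benzyloxy)butanoyl chloride | ClC(=O)C[C@@H](OCc1ccccc1)COCc1ccccc1 | intermediate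
13 | tert-butyl (3R)-3-{[(3R)-3,4-bis(benzyloxy)butanoyl]oxy}butanoate | C[C@H](CC(=O)OC(C)(C)C)OC(=O)C[C@@H](OCc1ccccc1)COCc1ccccc1 | intermediate
14 | (3R)-3-{[(3R)-3,4-bis(benzyloxy)butanoyl]oxy}butanoic acid | C[C@H](CC(=O)O)OC(=O)C[C@@H](OCc1ccccc1)COCc1ccccc1 | intermediate
15 | (3R)-3-{[(3R)-3,4-bis(benzyloxy)butanoyl]oxy}butanoyl chloride | C[C@H](CC(=O)Cl)OC(=O)C[C@@H](OCc1ccccc1)COCc1ccccc1 | intermediate
16 | (2R)-1-[7-(benzyloxy)-2,2-dimethyl-4-oxo-4H-1,3-benzodioxin-5-yl]propan-2-yl (3R)-3-{[(3R)-3,4-bis(benzyloxy)butanoyl]oxy}butanoate | C[C@H](CC(=O)O[C@H](C)Cc1cc(OCc2ccccc2)cc2OC(C)(C)OC(=O)c12)OC(=O)C[C@@H](OCc1ccccc1)COCc1ccccc1 | intermediate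
17 | benzyl (3S)-3-hydroxybutanoate | C[C@H](O)CC(=O)OCc1ccccc1 | starting material
18 | quinone ketene, (2R)-1-[3-(benzyloxy)-5-oxo-6-(oxomethylidene)cyclohexa-1,3-dien-1-yl]propan-2-yl (3R)-3-{[(3R)-3,4-bis(benzyloxy)butanoyl]oxy}butanoate | C[C@H](CC(=O)O[C@H](C)CC1=CC(OCc2ccccc2)=CC(=O)C1=C=O)OC(=O)C[C@@H](OCc1ccccc1)COCc1ccccc1 | intermediate
19 | benzyl (3S)-3-({4-(benzyloxy)-2-hydroxy-6-[(2R)-2-({(3R)-3-{[(3R)-3,4-bis(benzyloxy)butanoyl]oxy}butanoyl}oxy)propyl]benzoyl}oxy)butanoate | C[C@H](CC(=O)O[C@H](C)Cc1cc(OCc2ccccc2)cc(O)c1C(=O)O[C@@H](C)CC(=O)OCc1ccccc1)OC(=O)C[C@@H](OCc1ccccc1)COCc1ccccc1 | intermediate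
20 | target | C[C@H](CC(=O)O[C@H](C)Cc1cc(O)cc(O)c1C(=O)O[C@@H](C)CC(=O)O)OC(=O)C[C@@H](O)CO | target

**Step count and risks**

Total steps: 11. Longest linear sequence: 8 (steps 4 to 11, from dimethyl (R)-malate 7).

Step 3 (the proposed new coupling) is the most likely to fail, through hydrodetriflation of 3, slow oxidative addition at the hindered triflate, or closure of the product alcohol onto its dioxinone. The fallback uses known chemistry, sets out from 3 and 4 and returns at 6. Epoxide 4 is opened with LiI/AcOH in THF to isolated 5, which is silylated (TBSCl, imidazole, DMF) to tert-butyl{[(2R)-1-iodopropan-2-yl]oxy}dimethylsilane F1. Zinc insertion (Zn dust, LiCl, THF, 40 °C) gives [(2R)-2-{[tert-butyl(dimethyl)silyl]oxy}propyl]zinc iodide F2. A Negishi coupling of F2 with triflate 3 (Pd(OAc)2, SPhos, THF/DMA, 50 °C) gives 7-(benzyloxy)-5-[(2R)-2-{[tert-butyl(dimethyl)silyl]oxy}propyl]-2,2-dimethyl-4H-1,3-benzodioxin-4-one F3, and HF·pyridine in THF releases 6.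

Step 9 can fail by E1cB loss of the β-acyloxy group from acyl chloride 15 (crotonate formation) or by sluggish acylation of the hindered alcohol. The fallback sets out from 3 and returns at 16. Step 3 is run with bought (S)-propylene oxide (C[C@H]1CO1) in place of 4, which gives, through (2S)-1-iodopropan-2-ol F4, the enantiomeric alcohol 7-(benzyloxy)-5-[(2S)-2-hydroxypropyl]-2,2-dimethyl-4H-1,3-benzodioxin-4-one F5. A Mitsunobu esterification of F5 with acid 14 (PPh3, DIAD, toluene, 0 °C) then forms the ester C–O bond by SN2 with inversion to the (R)-configured 16, so the carboxyl group is never activated and cannot eliminate.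

Step 10 can fail if the hindered secondary β-hydroxy ester 17 captures ketene 18 too slowly and the ketene decays by other paths. The fallback sets out from 16 and returns at 19. Irradiation of 16 at 300 nm in THF/H2O (20:1) lets water trap 18 to give 4-(benzyloxy)-2-hydroxy-6-[(2R)-2-({(3R)-3-{[(3R)-3,4-bis(benzyloxy)butanoyl]oxy}butanoyl}oxy)propyl]benzoic acid F6. A Mitsunobu esterification of F6 with bought benzyl (3R)-3-hydroxybutanoate (C[C@@H](O)CC(=O)OCc1ccccc1; PPh3, DIAD, THF, 0 °C) alkylates the carboxylate in preference to the hydrogen-bonded phenol and inverts the carbinol centre, giving the (S)-ester 19.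

**Further compounds**
F1 | step 3 | tert-butyl{[(2R)-1-iodopropan-2-yl]oxy}dimethylsilane | C[C@@H](O[Si](C)(C)C(C)(C)C)CI
F2 | step 3 | [(2R)-2-{[tert-butyl(dimethyl)silyl]oxy}propyl]zinc iodide | C[C@@H](O[Si](C)(C)C(C)(C)C)C[Zn]I
F3 | step 3 | 7-(benzyloxy)-5-[(2R)-2-{[tert-butyl(dimethyl)silyl]oxy}propyl]-2,2-dimethyl-4H-1,3-benzodioxin-4-one | CC1(C)Oc2cc(OCc3ccccc3)cc(C[C@@H](C)O[Si](C)(C)C(C)(C)C)c2C(=O)O1
F4 | step 9 | (2S)-1-iodopropan-2-ol | C[C@H](O)CI
F5 | step 9 | 7-(benzyloxy)-5-[(2S)-2-hydroxypropyl]-2,2-dimethyl-4H-1,3-benzodioxin-4-one | CC1(C)Oc2cc(OCc3ccccc3)cc(C[C@H](C)O)c2C(=O)O1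
F6 | step 10 | 4-(benzyloxy)-2-hydroxy-6-[(2R)-2-({(3R)-3-{[(3R)-3,4-bis(benzyloxy)butanoyl]oxy}butanoyl}oxy)propyl]benzoic acid | C[C@H](CC(=O)O[C@H](C)Cc1cc(OCc2ccccc2)cc(O)c1C(=O)O)OC(=O)C[C@@H](OCc1ccccc1)COCc1ccccc1
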